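**Plan**

- Cuts, in retrosynthetic order: the four O‑alkyl bonds; the C3–aryl bond of the 8‑chloro‑7‑hydroxyisoflavone (unit 1); in the 5,7‑dihydroxyisoflavone (unit 2) the pyranone at C4–C4a and at C2; ring A of unit 2 at C8a–C4a and C5–C6 (C8a–C8 is broken and re‑formed), giving a 4‑aryloxy‑3‑ethoxycyclobutenone and ethoxyacetylene; the cyclobutenone into an aryloxyketene and a second ethoxyacetylene.
- Enabling feature: ring A of unit 2 carries oxygen at C8a (O1), C8 (aryl ether), C7 and C5, hydrogen at C6 and carbon at C4a. The ether carbon C8 lies between C7–O and C8a–O1, and a vinylketene benzannulation gives exactly this 2‑aryloxy‑3,5‑dialkoxyphenol, with its one free hydroxyl at the future O1.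
- Forward order: four‑membered ring, ring A, pyranone ring C of unit 2 (acylation ortho to the free hydroxyl, one‑carbon closure), borylation, Suzuki coupling with an 8‑chloro‑3‑iodo‑7‑methoxychromone made from 2‑chlororesorcinol, global dealkylation.
- Stereochemistry: the target has no stereocentre. The only one on the way, C4 of the racemic cyclobutenone, becomes the sp2 carbon C8 in the key step.

Key step: step 3

Remark: ethoxyacetylene is taken as its commercial hexane solution, and the diaryl ether of the target is taken as freely rotating (no atropisomers).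

**Route**

Step 1
Reactants: 1 (4‑bromophenoxy)acetic acid
Product: 2 (4‑bromophenoxy)acetyl chloride
Conditions: (COCl)2, cat. DMF, CH2Cl2, 0 °C to rt
Reagents that add atoms: oxalyl chloride, O=C(Cl)C(=O)Cl
Why: Vilsmeier‑type activation (oxalyl chloride with catalytic DMF) should convert the acid into its chloride under conditions to which the aryl bromide and the aryl alkyl ether are inert.

Step 2
Reactants: 2 (4‑bromophenoxy)acetyl chloride; 3 ethoxyacetylene
Product: 5 4‑(4‑bromophenoxy)‑3‑ethoxycyclobut‑2‑en‑1‑one (racemic), via (4‑bromophenoxy)ketene 4 (not isolated)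
Conditions: Et3N, 3 (2 equiv), Et2O, 0 °C to rt, slow addition of 2
Reagents that add atoms: none
Why: Triethylamine should dehydrochlorinate 2 to aryloxyketene 4, which is captured by the ynol ether in a ketene–alkyne [2+2] cycloaddition with the nucleophilic CH terminus of 3 on the ketene carbonyl carbon, as in the known preparation of 3‑ethoxycyclobutenones from acid chlorides; the stereocentre C4 forms as a racemate and is erased in step 3.

Step 3
Reactants: 5 4‑(4‑bromophenoxy)‑3‑ethoxycyclobut‑2‑en‑1‑one (racemic); 3 ethoxyacetylene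
Product: 10 2‑(4‑bromophenoxy)‑3,5‑diethoxyphenol, via vinylketene 6 (not isolated), via vinylcyclobutenone 7 (not isolated), via dienylketene 8 (not isolated), via cyclohexadienone 9 (not isolated)
Conditions: 3 (3 equiv), toluene, sealed tube, 80 °C then 110 °C
Reagents that add atoms: none
Why: Danheiser benzannulation: conrotatory four‑electron opening of 5 (aryloxy group turning outward) should give vinylketene 6, a ketene–ynol ether [2+2] cycloaddition vinylcyclobutenone 7, a second four‑electron opening dienylketene 8, and tautomerization of cyclohexadienone 9 the phenol. The closest known reactions are the thermal unions of cyclobutenones with alkoxy‑ and siloxyalkynes to resorcinol monoethers, among them 3‑ethoxycyclobutenone with ethoxyacetylene to 3,5‑diethoxyphenol, of which 5 is the 4‑aryloxy congener. Ring A closes by disrotatory six‑electron electrocyclization of 8 between the ketene carbon (future C8a) and the aryloxy‑bearing terminus (future C8), and the transient four‑membered ring of 7 closes by [2+2] cycloaddition. No stereocentre is formed, and the one in 5 becomes an arene carbon. The step needs the regiochemistry of the [2+2] addition, which the polarization of 3 secures: its CH terminus bonds to the ketene carbonyl carbon, so the new C–H lies ortho and the new ethoxy group meta to the hydroxyl, while the aryloxy carbon stays next to the hydroxyl because the C1–C4 bond of 5 is re‑formed. Excess alkyne and a start at 80 °C should limit capture of 6 by the product phenol and retro‑ene fragmentation of 3.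

Step 4
Reactants: 10 2‑(4‑bromophenoxy)‑3,5‑diethoxyphenol; 11 (4‑methoxyphenyl)acetic acid
Product: 12 1‑[3‑(4‑bromophenoxy)‑4,6‑diethoxy‑2‑hydroxyphenyl]‑2‑(4‑methoxyphenyl)ethan‑1‑one
Conditions: BF3·OEt2 (neat), 85 °C; aq. NaOAc work‑up
Reagents that add atoms: none
Why: BF3‑mediated Friedel–Crafts acylation (Nencki/Hoesch type, as used for 3,5‑dialkoxyphenols with arylacetic acids) should go ortho to the free hydroxyl through the aryl ester and its Fries shift to the BF2‑chelated ortho‑hydroxy ketone, and the only free ortho position is the future C4a.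

Step 5
Reactants: 12 1‑[3‑(4‑bromophenoxy)‑4,6‑diethoxy‑2‑hydroxyphenyl]‑2‑(4‑methoxyphenyl)ethan‑1‑one
Product: 14 8‑(4‑bromophenoxy)‑5,7‑diethoxy‑3‑(4‑methoxyphenyl)‑4H‑chromen‑4‑one, via enaminone 13 (not isolated)
Conditions: Me2NCH(OMe)2, toluene, 100 °C
Reagents that add atoms: N,N‑dimethylformamide dimethyl acetal, COC(OC)N(C)C
Why: Condensation of the benzylic methylene with the formamide acetal should give enaminone 13, and conjugate addition of the ortho‑phenol with loss of dimethylamine closes the pyranone, the standard deoxybenzoin route to isoflavones.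

Step 6
Reactants: 14 8‑(4‑bromophenoxy)‑5,7‑diethoxy‑3‑(4‑methoxyphenyl)‑4H‑chromen‑4‑one
Product: 15 5,7‑diethoxy‑3‑(4‑methoxyphenyl)‑8‑[4‑(4,4,5,5‑tetramethyl‑1,3,2‑dioxaborolan‑2‑yl)phenoxy]‑4H‑chromen‑4‑one
Conditions: B2pin2, Pd(dppf)Cl2, KOAc, 1,4‑dioxane, 90 °C
Reagents that add atoms: bis(pinacolato)diboron, CC1(C)OB(OC1(C)C)B1OC(C)(C)C(C)(C)O1
Why: Miyaura borylation: oxidative addition of the aryl bromide to zerovalent palladium, acetate‑assisted transmetalation with the diboron reagent and reductive elimination should give the aryl boronate, the weakly basic KOAc leaving the chromone intact.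

Step 7
Reactants: 16 2‑chlororesorcinol
Product: 17 1‑(3‑chloro‑2,4‑dihydroxyphenyl)ethan‑1‑one
Conditions: AcOH, BF3·OEt2, 90 °C
Reagents that add atoms: acetic acid, CC(=O)O
Why: Friedel–Crafts (Nencki) acetylation of the resorcinol should occur at C4, ortho to one hydroxyl and para to the other, and stop at the chelated ortho‑hydroxy ketone.

Step 8
Reactants: 17 1‑(3‑chloro‑2,4‑dihydroxyphenyl)ethan‑1‑one
Product: 18 1‑(3‑chloro‑2‑hydroxy‑4‑methoxyphenyl)ethan‑1‑one
Conditions: MeI (1.1 equiv), K2CO3, acetone, reflux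
Reagents that add atoms: iodomethane, CI
Why: Williamson etherification should be selective for the 4‑hydroxyl because the 2‑hydroxyl is held in a hydrogen bond to the ketone and is much less acidic and nucleophilic.

Step 9
Reactants: 18 1‑(3‑chloro‑2‑hydroxy‑4‑methoxyphenyl)ethan‑1‑one
Product: 19 (E)‑1‑(3‑chloro‑2‑hydroxy‑4‑methoxyphenyl)‑3‑(dimethylamino)prop‑2‑en‑1‑one
Conditions: Me2NCH(OMe)2, toluene, 90 °C
Reagents that add atoms: N,N‑dimethylformamide dimethyl acetal, COC(OC)N(C)C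
Why: Condensation of the methyl ketone with the formamide acetal should give the (E)‑enaminone, the usual precursor of 3‑substituted chromones.

Step 10
Reactants: 19 (E)‑1‑(3‑chloro‑2‑hydroxy‑4‑methoxyphenyl)‑3‑(dimethylamino)prop‑2‑en‑1‑one
Product: 20 8‑chloro‑3‑iodo‑7‑methoxy‑4H‑chromen‑4‑one
Conditions: I2, CHCl3, rt
Reagents that add atoms: iodine, II
Why: Iodine‑mediated cyclization of the ortho‑hydroxyaryl enaminone (Gammill chromone synthesis): iodination at the α‑carbon, addition of the phenol to the iminium carbon and loss of dimethylamine should give the 3‑iodochromone.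

Step 11
Reactants: 15 5,7‑diethoxy‑3‑(4‑methoxyphenyl)‑8‑[4‑(4,4,5,5‑tetramethyl‑1,3,2‑dioxaborolan‑2‑yl)phenoxy]‑4H‑chromen‑4‑one; 20 8‑chloro‑3‑iodo‑7‑methoxy‑4H‑chromen‑4‑one
Product: 21 8‑[4‑(8‑chloro‑7‑methoxy‑4‑oxo‑4H‑chromen‑3‑yl)phenoxy]‑5,7‑diethoxy‑3‑(4‑methoxyphenyl)‑4H‑chromen‑4‑one
Conditions: Pd(PPh3)4, K2CO3, 1,4‑dioxane/H2O, 80 °C
Reagents that add atoms: none
Why: Suzuki–Miyaura coupling of a 3‑iodochromone with an arylboronate is the standard isoflavone construction, and oxidative addition at the C–I bond should be far faster than at the hindered, electron‑rich C–Cl bond.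

Step 12
Reactants: 21 8‑[4‑(8‑chloro‑7‑methoxy‑4‑oxo‑4H‑chromen‑3‑yl)phenoxy]‑5,7‑diethoxy‑3‑(4‑methoxyphenyl)‑4H‑chromen‑4‑one
Product: 22 bisoflavolin H
Conditions: BBr3 (excess), CH2Cl2, −78 °C to 40 °C; then MeOH, H2O
Reagents that add atoms: none
Why: Lewis acid ether cleavage: BBr3 should coordinate each alkyl aryl ether oxygen and bromide remove the methyl or ethyl group by SN2, while the diaryl ether (no sp3 carbon), the aryl chloride and both chromones are untouched, as in the usual dealkylation of isoflavone ethers.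

**Compound list**

1 | (4‑bromophenoxy)acetic acid | OC(=O)COc1ccc(Br)cc1 | starting material
2 | (4‑bromophenoxy)acetyl chloride | ClC(=O)COc1ccc(Br)cc1 | intermediate
3 | ethoxyacetylene (ethoxyethyne) | CCOC#C | starting material
4 | (4‑bromophenoxy)ketene, 2‑(4‑bromophenoxy)ethen‑1‑one | O=C=COc1ccc(Br)cc1 | intermediate
5 | 4‑(4‑bromophenoxy)‑3‑ethoxycyclobut‑2‑en‑1‑one (racemic) | CCOC1=CC(=O)C1Oc1ccc(Br)cc1 | intermediate
6 | (3Z)‑4‑(4‑bromophenoxy)‑3‑ethoxybuta‑1,3‑dien‑1‑one | O=C=C/C(OCC)=C/Oc1ccc(Br)cc1 | intermediate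
7 | 4‑[(Z)‑2‑(4‑bromophenoxy)‑1‑ethoxyethenyl]‑3‑ethoxycyclobut‑2‑en‑1‑one (racemic) | CCOC1=CC(=O)C1/C(OCC)=C/Oc1ccc(Br)cc1 | intermediate
8 | (3E,5Z)‑6‑(4‑bromophenoxy)‑3,5‑diethoxyhexa‑1,3,5‑trien‑1‑one | O=C=C/C(OCC)=C\C(OCC)=C\Oc1ccc(Br)cc1 | intermediate
9 | 6‑(4‑bromophenoxy)‑3,5‑diethoxycyclohexa‑2,4‑dien‑1‑one (racemic) | CCOC1=CC(=O)C(Oc2ccc(Br)cc2)C(OCC)=C1 | intermediate
10 | 2‑(4‑bromophenoxy)‑3,5‑diethoxyphenol | CCOc1cc(O)c(Oc2ccc(Br)cc2)c(OCC)c1 | intermediate
11 | (4‑methoxyphenyl)acetic acid | COc1ccc(CC(=O)O)cc1 | starting material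
12 | 1‑[3‑(4‑bromophenoxy)‑4,6‑diethoxy‑2‑hydroxyphenyl]‑2‑(4‑methoxyphenyl)ethan‑1‑one | CCOc1cc(OCC)c(C(=O)Cc2ccc(OC)cc2)c(O)c1Oc1ccc(Br)cc1 | intermediate
13 | 1‑[3‑(4‑bromophenoxy)‑4,6‑diethoxy‑2‑hydroxyphenyl]‑3‑(dimethylamino)‑2‑(4‑methoxyphenyl)prop‑2‑en‑1‑one (alkene geometry not fixed) | CCOc1cc(OCC)c(C(=O)C(=CN(C)C)c2ccc(OC)cc2)c(O)c1Oc1ccc(Br)cc1 | intermediate
14 | 8‑(4‑bromophenoxy)‑5,7‑diethoxy‑3‑(4‑methoxyphenyl)‑4H‑chromen‑4‑one | CCOc1cc(OCC)c2c(=O)c(-c3ccc(OC)cc3)coc2c1Oc1ccc(Br)cc1 | intermediate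
15 | 5,7‑diethoxy‑3‑(4‑methoxyphenyl)‑8‑[4‑(4,4,5,5‑tetramethyl‑1,3,2‑dioxaborolan‑2‑yl)phenoxy]‑4H‑chromen‑4‑one | CCOc1cc(OCC)c2c(=O)c(-c3ccc(OC)cc3)coc2c1Oc1ccc(B2OC(C)(C)C(C)(C)O2)cc1 | intermediate
16 | 2‑chlororesorcinol (2‑chlorobenzene‑1,3‑diol) | Oc1cccc(O)c1Cl | starting material
17 | 1‑(3‑chloro‑2,4‑dihydroxyphenyl)ethan‑1‑one | CC(=O)c1ccc(O)c(Cl)c1O | intermediate
18 | 1‑(3‑chloro‑2‑hydroxy‑4‑methoxyphenyl)ethan‑1‑one | COc1ccc(C(C)=O)c(O)c1Cl | intermediate
19 | (E)‑1‑(3‑chloro‑2‑hydroxy‑4‑methoxyphenyl)‑3‑(dimethylamino)prop‑2‑en‑1‑one | COc1ccc(C(=O)/C=C/N(C)C)c(O)c1Cl | intermediate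
20 | 8‑chloro‑3‑iodo‑7‑methoxy‑4H‑chromen‑4‑one | COc1ccc2c(c1Cl)occ(I)c2=O | intermediate
21 | 8‑[4‑(8‑chloro‑7‑methoxy‑4‑oxo‑4H‑chromen‑3‑yl)phenoxy]‑5,7‑diethoxy‑3‑(4‑methoxyphenyl)‑4H‑chromen‑4‑one | CCOc1cc(OCC)c2c(=O)c(-c3ccc(OC)cc3)coc2c1Oc1ccc(-c2coc3c(Cl)c(OC)ccc3c2=O)cc1 | intermediate
22 | bisoflavolin H, 8‑[4‑(8‑chloro‑7‑hydroxy‑4‑oxo‑4H‑chromen‑3‑yl)phenoxy]‑5,7‑dihydroxy‑3‑(4‑hydroxyphenyl)‑4H‑chromen‑4‑one | O=c1c(-c2ccc(Oc3c(O)cc(O)c4c(=O)c(-c5ccc(O)cc5)coc34)cc2)coc2c(Cl)c(O)ccc12 | target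

**Count and risks**

Total steps: 12. Longest linear sequence: 8 steps (steps 1–6, 11 and 12); the iodochromone branch (steps 7–10) joins at step 11.

Step 3 (key benzannulation). The vinylketene may be consumed by oligomerization or by acylating the product phenol, the alkyne may fragment before it is captured, or the cascade may stall at vinylcyclobutenone 7. The fallback takes ring A from the unsubstituted parent benzannulation and makes the aryl ether by an Ullmann coupling with CuI. It sets out from 3 and comes back at 10.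
- Heating 3 alone in toluene (sealed tube, 120 °C) lets part of it lose ethene to ketene F1, which adds to 3 to give 3‑ethoxycyclobut‑2‑en‑1‑one F2 and is carried on by more 3 to 3,5‑diethoxyphenol F3.
- Phenoxide‑directed ortho‑formylation (MgCl2, Et3N, paraformaldehyde, MeCN, reflux) gives 2,4‑diethoxy‑6‑hydroxybenzaldehyde F4.
- MOMCl and iPr2NEt in CH2Cl2 give 2,4‑diethoxy‑6‑(methoxymethoxy)benzaldehyde F5.
- Baeyer–Villiger (Dakin‑type) oxidation with mCPBA in CH2Cl2 gives 2,4‑diethoxy‑6‑(methoxymethoxy)phenyl formate F6, and K2CO3 in MeOH frees 2,4‑diethoxy‑6‑(methoxymethoxy)phenol F7.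
- Ullmann coupling with 1‑bromo‑4‑iodobenzene (CuI, picolinic acid, K3PO4, DMSO, 90 °C) gives 2‑(4‑bromophenoxy)‑1,5‑diethoxy‑3‑(methoxymethoxy)benzene F8.
- HCl in MeOH removes the acetal and returns 10.

Step 2 (ketene–ynol ether cycloaddition). Oligomerization of ketene 4 may outrun the cycloaddition, or the vinylogous ester 5 may be lost by hydrolysis on isolation. The fallback reaches vinylketene 6 without a cyclobutenone, by 1,4‑dehydrochlorination of an unsaturated acid chloride. It sets out from 2 and comes back at 10.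
- Claisen acylation of the lithium enolate of ethyl acetate with 2 (LiN(SiMe3)2, THF, −78 °C) gives ethyl 4‑(4‑bromophenoxy)‑3‑oxobutanoate F9.
- HC(OEt)3 with catalytic H2SO4 in EtOH gives ethyl (E)‑4‑(4‑bromophenoxy)‑3‑ethoxybut‑2‑enoate F10.
- LiOH in THF/H2O, then careful acidification, gives (E)‑4‑(4‑bromophenoxy)‑3‑ethoxybut‑2‑enoic acid F11.
- (COCl)2 with catalytic DMF gives (E)‑4‑(4‑bromophenoxy)‑3‑ethoxybut‑2‑enoyl chloride F12.
- Et3N in toluene in the presence of 3 (rt, then 80 °C) removes HCl across the γ‑CH2 and the acyl chloride to give 6, which runs through 7, 8 and 9 to 10.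

Step 4 (C‑acylation). Acylation may occur at the position between the two ethoxy groups (para to the hydroxyl), or the Lewis acid may cause partial de‑ethylation. The fallback installs the carbonyl carbon by a strictly ortho formylation and adds the benzyl group afterwards. It sets out from 10 and comes back at 12.
- MgCl2, Et3N and paraformaldehyde in MeCN at reflux give 3‑(4‑bromophenoxy)‑4,6‑diethoxy‑2‑hydroxybenzaldehyde F13.
- 4‑Methoxybenzylmagnesium chloride (2.2 equiv, THF, 0 °C) gives 1‑[3‑(4‑bromophenoxy)‑4,6‑diethoxy‑2‑hydroxyphenyl]‑2‑(4‑methoxyphenyl)ethan‑1‑ol F14 (racemic).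
- MnO2 in CH2Cl2 oxidizes the benzylic alcohol to 12.

**Further compounds**

F1 | step 3 | ketene (ethenone) | C=C=O
F2 | step 3 | 3‑ethoxycyclobut‑2‑en‑1‑one | CCOC1=CC(=O)C1
F3 | step 3 | 3,5‑diethoxyphenol | CCOc1cc(O)cc(OCC)c1
F4 | step 3 | 2,4‑diethoxy‑6‑hydroxybenzaldehyde | CCOc1cc(O)c(C=O)c(OCC)c1
F5 | step 3 | 2,4‑diethoxy‑6‑(methoxymethoxy)benzaldehyde | CCOc1cc(OCOC)c(C=O)c(OCC)c1
F6 | step 3 | 2,4‑diethoxy‑6‑(methoxymethoxy)phenyl formate | CCOc1cc(OCOC)c(OC=O)c(OCC)c1
F7 | step 3 | 2,4‑diethoxy‑6‑(methoxymethoxy)phenol | CCOc1cc(OCOC)c(O)c(OCC)c1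
F8 | step 3 | 2‑(4‑bromophenoxy)‑1,5‑diethoxy‑3‑(methoxymethoxy)benzene | CCOc1cc(OCOC)c(Oc2ccc(Br)cc2)c(OCC)c1
F9 | step 2 | ethyl 4‑(4‑bromophenoxy)‑3‑oxobutanoate | CCOC(=O)CC(=O)COc1ccc(Br)cc1
F10 | step 2 | ethyl (E)‑4‑(4‑bromophenoxy)‑3‑ethoxybut‑2‑enoate | CCO/C(COc1ccc(Br)cc1)=C/C(=O)OCC
F11 | step 2 | (E)‑4‑(4‑bromophenoxy)‑3‑ethoxybut‑2‑enoic acid | CCO/C(COc1ccc(Br)cc1)=C/C(=O)O
F12 | step 2 | (E)‑4‑(4‑bromophenoxy)‑3‑ethoxybut‑2‑enoyl chloride | CCO/C(COc1ccc(Br)cc1)=C/C(=O)Cl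
F13 | step 4 | 3‑(4‑bromophenoxy)‑4,6‑diethoxy‑2‑hydroxybenzaldehyde | CCOc1cc(OCC)c(C=O)c(O)c1Oc1ccc(Br)cc1
F14 | step 4 | 1‑[3‑(4‑bromophenoxy)‑4,6‑diethoxy‑2‑hydroxyphenyl]‑2‑(4‑methoxyphenyl)ethan‑1‑ol (racemic) | CCOc1cc(OCC)c(C(O)Cc2ccc(OC)cc2)c(O)c1Oc1ccc(Br)cc1
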